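**Retrosynthetic overview**

- Feature: the pyranone is fused to the arene at C4a–C8a. O1 (on C8a) and the C4 carbonyl (on C4a) are ortho, the C5 oxygen flanks C4a and the C7 oxygen is para to C4a. This is the pattern left when an O-nucleophile and an acyl group add across the triple bond of 3,5-dimethoxybenzyne.
- Last disconnection: the target comes from 5,7-dimethoxy-2-nonadecylchromone by cleavage of the two aryl methyl ethers.
- Key disconnection: O1–C8a, C4a–C4 and O1–C2 in one operation, from 3,5-dimethoxybenzyne (released from its 2-silylaryl triflate) and docos-2-ynoic acid. The pyranone is the only ring formed; the benzene ring is bought.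
- Silyl triflate: from 3,5-dimethoxyphenol by ortho-bromination, O-silylation, retro-Brook shift and triflation.
- Acid: from 1-bromononadecane by acetylide alkylation and carboxylation (C19 + C2 + C1).

Key step: step 6

Remark: the target has no stereogenic element, so the call for a single enantiomer is met as it stands and no step needs stereocontrol.

**Route**

Step 1
Reactants: 1 3,5-dimethoxyphenol
Product: 2 2-bromo-3,5-dimethoxyphenol
Conditions: NBS (1.0 equiv), CH2Cl2, −78 °C → rt; chromatography
Reagents that add atoms: N-bromosuccinimide, O=C1CCC(=O)N1Br
Why: Electrophilic aromatic bromination, in which the two equivalent positions ortho to the hydroxyl (each also para to a methoxy group) are favoured statistically and sterically over the single position between the two methoxy groups, and one equivalent of NBS at low temperature should stop at the monobromide, the minor 4-bromo isomer being removed by chromatography.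

Step 2
Reactants: 2 2-bromo-3,5-dimethoxyphenol
Product: 3 (2-bromo-3,5-dimethoxyphenoxy)trimethylsilane
Conditions: HMDS, THF, 70 °C; evaporation, crude used directly
Reagents that add atoms: hexamethyldisilazane, C[Si](C)(C)N[Si](C)(C)C
Why: O-Silylation of a phenol with HMDS gives the aryl trimethylsilyl ether with ammonia as the only by-product, so the moisture-sensitive ether can be carried on without purification.

Step 3
Reactants: 3 (2-bromo-3,5-dimethoxyphenoxy)trimethylsilane
Product: 6 3,5-dimethoxy-2-(trimethylsilyl)phenyl trifluoromethanesulfonate, via aryllithium 4 (not isolated), via silylphenoxide 5 (not isolated)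
Conditions: n-BuLi (1.1 equiv), THF, −100 → −78 °C; then Tf2O (1.2 equiv), −100 °C → rt
Reagents that add atoms: trifluoromethanesulfonic anhydride, O=S(=O)(OS(=O)(=O)C(F)(F)F)C(F)(F)F
Why: Bromine–lithium exchange gives aryllithium 4, which undergoes a fast 1,3 O→C silyl shift (retro-Brook rearrangement) driven by the change from carbanion to phenoxide, and the lithium phenoxide 5 is O-sulfonylated by triflic anhydride in the same flask.

Step 4
Reactants: 7 1-bromononadecane
Product: 8 henicos-1-yne
Conditions: lithium acetylide–ethylenediamine complex (1.5 equiv), DMSO/THF, 0 °C → rt
Reagents that add atoms: lithium acetylide–ethylenediamine complex, [Li+].[C-]#C.NCCN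
Why: SN2 alkylation of lithium acetylide by a primary bromide in a dipolar aprotic medium is a standard route to terminal alkynes, and the mono-acetylide complex avoids double alkylation.

Step 5
Reactants: 8 henicos-1-yne
Product: 10 docos-2-ynoic acid, via lithium henicosynide 9 (not isolated)
Conditions: n-BuLi (1.05 equiv), THF, −40 → 0 °C; CO2, −78 °C → rt; 1 M HCl
Reagents that add atoms: carbon dioxide, O=C=O
Why: Deprotonation of the terminal alkyne by n-butyllithium and carboxylation of the lithium acetylide with carbon dioxide is the standard synthesis of alk-2-ynoic acids.

Step 6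
Reactants: 6 3,5-dimethoxy-2-(trimethylsilyl)phenyl trifluoromethanesulfonate; 10 docos-2-ynoic acid
Product: 14 5,7-dimethoxy-2-nonadecylchromone, via 3,5-dimethoxybenzyne 11 (not isolated), via aryl anion ester 12 (not isolated), via hydroxyaryl ynone 13 (not isolated)
Conditions: 6 (1.5 equiv), 10 (1.0 equiv), CsF (4 equiv), THF, 125 °C, sealed tube
Reagents that add atoms: none
Why: Fluoride attack on silicon and loss of triflate release 3,5-dimethoxybenzyne 11; the caesium carboxylate of 10 adds to the aryne carbon remote from the flanking methoxy group (the future C8a), and the aryl anion 12 formed at the future C4a attacks the neighbouring ester carbonyl through a four-membered transition state, the C–O bond opening to the ortho-acyl phenoxide of 13 (net insertion of the aryne into the acid C–O bond, an anionic Fries-type 1,3 O→C acyl shift). The phenoxide then adds to the β-carbon of the ynone and the resulting allenolate is protonated at C3 by a further molecule of acid, which passes the carboxylate on. The closest known reaction type is the fluoride-induced insertion of arynes into the C–O bond of carboxylic acids to give ortho-hydroxyaryl ketones, which with acrylic and arylpropiolic acids runs on to 4-chromanones and flavones. The one ring formed, the pyranone, is closed by a 6-endo-dig oxa-Michael addition, and no stereocentre is created. Two selectivities are needed: carboxylate attack at the aryne carbon meta to the future C5 methoxy group, secured by the inductive pull of that group, which distorts the aryne and stabilises the developing ortho carbanion (the more remote methoxy group has only a weak influence), and acyl transfer in preference to protonation of 12, favoured by the aprotic medium, the high temperature and the intramolecular reach of the ester carbonyl. Closure 6-endo rather than 5-exo is expected because the phenoxide attacks the polarised β-carbon of an alkyl ynone in an aprotic solvent.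

Step 7
Reactants: 14 5,7-dimethoxy-2-nonadecylchromone
Product: 15 5,7-dihydroxy-2-nonadecylchromone
Conditions: BBr3 (6 equiv), CH2Cl2, −78 °C → rt; MeOH then water
Reagents that add atoms: none
Why: Lewis-acid cleavage of aryl methyl ethers with boron tribromide, in which the C5 ether chelated to the C4 carbonyl should go first and the C7 ether with excess reagent at room temperature, while the pyranone and the saturated chain are inert to the reagent.

**Compound list**

1 | 3,5-dimethoxyphenol | COc1cc(O)cc(OC)c1 | starting material
2 | 2-bromo-3,5-dimethoxyphenol | COc1cc(O)c(Br)c(OC)c1 | intermediate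
3 | (2-bromo-3,5-dimethoxyphenoxy)trimethylsilane | COc1cc(O[Si](C)(C)C)c(Br)c(OC)c1 | intermediate
4 | (2-lithio-3,5-dimethoxyphenoxy)trimethylsilane (aryllithium) | COc1cc(O[Si](C)(C)C)c([Li])c(OC)c1 | intermediate
5 | 3,5-dimethoxy-2-(trimethylsilyl)phenol (in the flask as its lithium phenoxide) | COc1cc(O)c([Si](C)(C)C)c(OC)c1 | intermediate
6 | 3,5-dimethoxy-2-(trimethylsilyl)phenyl trifluoromethanesulfonate | COc1cc(OC)c([Si](C)(C)C)c(OS(=O)(=O)C(F)(F)F)c1 | intermediate
7 | 1-bromononadecane | CCCCCCCCCCCCCCCCCCCBr | starting material
8 | henicos-1-yne | CCCCCCCCCCCCCCCCCCCC#C | intermediate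
9 | lithium henicos-1-yn-1-ide | CCCCCCCCCCCCCCCCCCCC#C[Li] | intermediate
10 | docos-2-ynoic acid | CCCCCCCCCCCCCCCCCCCC#CC(=O)O | intermediate
11 | 3,5-dimethoxybenzyne | COC1=CC(OC)=CC#C1 | intermediate
12 | caesium 2-(docos-2-ynoyloxy)-4,6-dimethoxybenzenide (aryl anion ester) | CCCCCCCCCCCCCCCCCCCC#CC(=O)Oc1cc(OC)cc(OC)[c-]1.[Cs+] | intermediate
13 | 1-(2-hydroxy-4,6-dimethoxyphenyl)docos-2-yn-1-one (in the flask as its caesium phenoxide) | CCCCCCCCCCCCCCCCCCCC#CC(=O)c1c(O)cc(OC)cc1OC | intermediate
14 | 5,7-dimethoxy-2-nonadecylchromone | CCCCCCCCCCCCCCCCCCCc1cc(=O)c2c(OC)cc(OC)cc2o1 | intermediate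
15 | 5,7-dihydroxy-2-nonadecylchromone | CCCCCCCCCCCCCCCCCCCc1cc(=O)c2c(O)cc(O)cc2o1 | target

**Step count**

Total: 7 steps. Longest linear sequence: 5 steps (steps 1, 2, 3, 6, 7); the acid branch (steps 4, 5) joins at step 6.

**Steps most likely to fail**

1. Step 6 (aryne insertion cascade). Possible failures:
- the aryl anion may be protonated before the acyl shift, which stops the cascade at the aryl ester stage;
- the caesium alkynoate may lose carbon dioxide at 125 °C;
- fluoride or carboxylate may add to the ynone;
- excess aryne may arylate the phenoxide before it cyclises.

Fallback: the same two fragments are joined stepwise by organolithium chemistry, setting out from 2 and 10 and coming back to the route at 13 and then 14. Phenol 2 would be protected (MOMCl, i-Pr2NEt, CH2Cl2) as 2-bromo-1,5-dimethoxy-3-(methoxymethoxy)benzene F1. Acid 10 would be coupled with N,O-dimethylhydroxylamine hydrochloride (EDC, N-methylmorpholine, CH2Cl2) to N-methoxy-N-methyldocos-2-ynamide F2. Bromine–lithium exchange on F1 (n-BuLi, THF, −78 °C) and addition of the aryllithium to F2, with a cold acidic quench to keep the released amine from adding to the ynone, should give 1-[2,4-dimethoxy-6-(methoxymethoxy)phenyl]docos-2-yn-1-one F3. Aqueous HCl in THF would remove the acetal to give 13, which K2CO3 in acetone should close 6-endo to 14.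

2. Step 1 (bromination). Possible failures: bromination between the two methoxy groups, or double bromination, may compete, and the isomers may be hard to separate.

Fallback: the silicon is placed by directed ortho-metalation instead of halogenation, setting out from 1 and coming back at 5 and then 6, so that steps 1–3 are bypassed. Phenol 1 with isopropyl isocyanate and Et3N in CH2Cl2 would give 3,5-dimethoxyphenyl N-isopropylcarbamate F4. N-Silylation in the flask (TBSOTf, TMEDA, Et2O), lithiation with n-BuLi at −78 °C at the position between carbamate and methoxy (both groups direct there), and a TMSCl quench with aqueous work-up should give 3,5-dimethoxy-2-(trimethylsilyl)phenyl N-isopropylcarbamate F5. DBU and Et2NH in MeCN at 40 °C would cleave the carbamate to 5 (as its amidinium phenoxide), which PhNTf2 added to the same flask would convert into 6.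

3. Step 7 (global demethylation). Possible failures: the unchelated C7 ether may be cleaved only in part, or forcing conditions with BBr3 may degrade the pyranone.

Fallback: the two ethers are removed in separate operations by different mechanisms, setting out from 14 and coming back at 15. BCl3 in CH2Cl2 at 0 °C should cleave only the chelated ether to give 5-hydroxy-7-methoxy-2-nonadecylchromone F6. A pyridine hydrochloride melt at about 190 °C (protonation of the ether and SN2 attack of chloride on the methyl group) should then free the C7 hydroxyl to give 15.

**Further compounds**

F1 | step 6 | 2-bromo-1,5-dimethoxy-3-(methoxymethoxy)benzene | COCOc1cc(OC)cc(OC)c1Br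
F2 | step 6 | N-methoxy-N-methyldocos-2-ynamide | CCCCCCCCCCCCCCCCCCCC#CC(=O)N(C)OC
F3 | step 6 | 1-[2,4-dimethoxy-6-(methoxymethoxy)phenyl]docos-2-yn-1-one | CCCCCCCCCCCCCCCCCCCC#CC(=O)c1c(OCOC)cc(OC)cc1OC
F4 | step 1 | 3,5-dimethoxyphenyl N-isopropylcarbamate | COc1cc(OC)cc(OC(=O)NC(C)C)c1
F5 | step 1 | 3,5-dimethoxy-2-(trimethylsilyl)phenyl N-isopropylcarbamate | COc1cc(OC)c([Si](C)(C)C)c(OC(=O)NC(C)C)c1
F6 | step 7 | 5-hydroxy-7-methoxy-2-nonadecylchromone | CCCCCCCCCCCCCCCCCCCc1cc(=O)c2c(O)cc(OC)cc2o1
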